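The route rests on cutting the O1–C2 bond of the dimethylchroman ring and tracing it to an oxa-6π electrocyclisation. In one operation, 2,4-dihydroxyacetophenone and prenal form the C4–C4a bond, a 1-oxatriene (ortho-quinone methide) and the closed 2H-pyran, with no prenyl group or halogen installed beforehand. The step exploits C4a, which lies between the oxygen-bearing carbons C5 and C8a of the chroman benzene ring. It also exploits the carbon substituent at C6: as an acetyl group it chelates the C5 hydroxyl, so only the para oxygen becomes O1. The same acetyl group is then transposed (Willgerodt–Kindler) into the arylacetic acid that builds the coumarin by Perkin condensation.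

Key step: step 1

Remark: the target has no stereocentre. The only stereodescriptor in the route is the Z geometry of the transient oxatriene 3.

Step 1
Reactants: 1 2,4-dihydroxyacetophenone; 2 3-methylbut-2-enal (prenal)
Product: 4 1-(5-hydroxy-2,2-dimethyl-2H-chromen-6-yl)ethan-1-one, via ortho-quinone methide 3 (not isolated)
Conditions: pyridine, 140 °C, sealed tube
Reagents that add atoms: none
Why: Pyridine promotes a phenol-aldol (1,2-) addition of C3 of 1 (the future C4a) to the aldehyde of 2 and loss of water, giving the 1-oxatriene 3, whose carbonyl oxygen then bonds to the dimethyl-substituted terminus. The closest known reaction type is the base-mediated formal [3+3] chromenylation of acylresorcinols with enals (Knoevenagel-type condensation followed by oxa-6π electrocyclisation). The single ring formed, the 2H-pyran, closes by a thermal disrotatory oxa-6π electrocyclisation driven by the return of aromaticity. No stereocentre arises because C2 carries two methyl groups. Two selectivities are needed, C–C bond formation at C3 rather than C5 of 1 and closure through the C4 oxygen rather than the C2 oxygen: the acetyl carbonyl chelates the C2 hydroxyl, which makes C3 (flanked by both oxygens) the most nucleophilic carbon and leaves only the C4 oxygen free to become the oxatriene carbonyl. Because the electrocyclisation is reversible, the chelated isomer 4 should also be the thermodynamic product, and no second annulation is possible since the remaining hydroxyl has no free ortho position.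

Step 2
Reactants: 4 1-(5-hydroxy-2,2-dimethyl-2H-chromen-6-yl)ethan-1-one
Product: 5 1-(5-methoxy-2,2-dimethyl-2H-chromen-6-yl)ethan-1-one
Conditions: MeI, K2CO3, DMF, 50 °C
Reagents that add atoms: iodomethane, CI
Why: Williamson ether synthesis, in which carbonate in a dipolar aprotic solvent breaks the chelate and the only acidic hydroxyl is methylated, while K2CO3 is too weak to enolise the ketone for C-methylation.

Step 3
Reactants: 5 1-(5-methoxy-2,2-dimethyl-2H-chromen-6-yl)ethan-1-one
Product: 6 1-(5-methoxy-2,2-dimethylchroman-6-yl)ethan-1-one
Conditions: H2 (1 atm), Pd/C, EtOAc, rt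
Reagents that add atoms: none
Why: Catalytic hydrogenation, in which the cis-disubstituted styrene-type C3–C4 double bond should be saturated well before the electron-rich aryl ketone is touched; it is placed here because the alkene would not survive sulfur at 130 °C in step 4.

Step 4
Reactants: 6 1-(5-methoxy-2,2-dimethylchroman-6-yl)ethan-1-one
Product: 8 2-(5-methoxy-2,2-dimethylchroman-6-yl)acetic acid, via thiomorpholide 7 (not isolated)
Conditions: S8, morpholine, 130 °C; then NaOH, EtOH/H2O, reflux; HCl
Reagents that add atoms: sulfur, S1SSSSSSS1, and morpholine, C1COCCN1 (atoms of 7 only); sodium hydroxide, [Na+].[OH-] (both oxygen atoms of the acid group of 8)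
Why: Willgerodt–Kindler reaction, in which enamine formation and sulfur-mediated migration of the oxidised carbon to the chain end give the thioamide, as is well established for ortho- and para-alkoxyacetophenones; alkaline hydrolysis then frees the acid while the aryl ethers are inert to base.

Step 5
Reactants: 9 5-methoxyresorcinol (3,5-dihydroxyanisole)
Product: 11 2,4-dihydroxy-6-methoxybenzaldehyde, via iminium chloride 10 (not isolated)
Conditions: POCl3, DMF, MeCN, 0 °C to rt; then H2O, 50 °C
Reagents that add atoms: N,N-dimethylformamide, CN(C)C=O (formyl carbon); water, O (formyl oxygen); phosphoryl chloride, O=P(Cl)(Cl)Cl (chloride counter-ion of 10 only)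
Why: Vilsmeier–Haack formylation, in which the chloroiminium ion should prefer the two equivalent ring positions para to one hydroxyl and ortho to the other over the site between both hydroxyls; any isomeric 2,6-dihydroxy aldehyde is removable by crystallisation or chromatography.

Step 6
Reactants: 8 2-(5-methoxy-2,2-dimethylchroman-6-yl)acetic acid; 11 2,4-dihydroxy-6-methoxybenzaldehyde
Product: 13 7-hydroxy-5-methoxy-3-(5-methoxy-2,2-dimethylchroman-6-yl)-2H-chromen-2-one (target), via coumarin acetate 12 (not isolated)
Conditions: Ac2O, Et3N, 110 °C; evaporate; then HCl (cat.), MeOH, reflux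
Reagents that add atoms: acetic anhydride, CC(=O)OC(C)=O (acetyl group of 12 only)
Why: Perkin (Oglialoro) condensation, in which the mixed anhydride of 8 acylates the chelated phenol of 11 and the activated methylene condenses with the neighbouring aldehyde, with loss of water, to give the 3-arylcoumarin with its C7 hydroxyl masked in situ as the acetate; acid-catalysed methanolysis then removes the acetate without touching the lactone, the aryl methyl ethers or the chroman.

Compound list
1 | 2,4-dihydroxyacetophenone | CC(=O)c1ccc(O)cc1O | starting material
2 | 3-methylbut-2-enal | CC(C)=CC=O | starting material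
3 | (Z)-4-acetyl-3-hydroxy-2-(3-methylbut-2-en-1-ylidene)cyclohexa-3,5-dien-1-one | CC(=O)C1=C(O)/C(=C/C=C(C)C)C(=O)C=C1 | intermediate
4 | 1-(5-hydroxy-2,2-dimethyl-2H-chromen-6-yl)ethan-1-one | CC(=O)c1ccc2OC(C)(C)C=Cc2c1O | intermediate
5 | 1-(5-methoxy-2,2-dimethyl-2H-chromen-6-yl)ethan-1-one | CC(=O)c1ccc2OC(C)(C)C=Cc2c1OC | intermediate
6 | 1-(5-methoxy-2,2-dimethylchroman-6-yl)ethan-1-one | CC(=O)c1ccc2OC(C)(C)CCc2c1OC | intermediate
7 | 2-(5-methoxy-2,2-dimethylchroman-6-yl)-1-(morpholin-4-yl)ethane-1-thione | S=C(Cc1ccc2OC(C)(C)CCc2c1OC)N1CCOCC1 | intermediate
8 | 2-(5-methoxy-2,2-dimethylchroman-6-yl)acetic acid | OC(=O)Cc1ccc2OC(C)(C)CCc2c1OC | intermediate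
9 | 5-methoxyresorcinol | COc1cc(O)cc(O)c1 | starting material
10 | N-[(2,4-dihydroxy-6-methoxyphenyl)methylidene]-N-methylmethanaminium chloride | C[N+](C)=Cc1c(O)cc(O)cc1OC.[Cl-] | intermediate
11 | 2,4-dihydroxy-6-methoxybenzaldehyde | COc1cc(O)cc(O)c1C=O | intermediate
12 | 5-methoxy-3-(5-methoxy-2,2-dimethylchroman-6-yl)-2-oxo-2H-chromen-7-yl acetate | COc1c(-c2cc3c(OC)cc(OC(C)=O)cc3oc2=O)ccc2c1CCC(C)(C)O2 | intermediate
13 | 7-hydroxy-5-methoxy-3-(5-methoxy-2,2-dimethylchroman-6-yl)-2H-chromen-2-one (CNP0139207.0) | COc1c(-c2cc3c(OC)cc(O)cc3oc2=O)ccc2c1CCC(C)(C)O2 | target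

Total step count: 6. Longest linear sequence: 5 (steps 1, 2, 3, 4, 6).

Steps most likely to fail

Step 1: self-condensation of the enal at 140 °C, incomplete conversion and some attack at C5 of 1 may erode the annulation. The fallback reaches the same oxatriene by a sigmatropic route instead of a condensation. It sets out from 1, whose non-chelated C4 hydroxyl is alkylated with 3-chloro-3-methylbut-1-yne (K2CO3, KI, DMF, 65 °C). This gives the propargyl ether 1-[2-hydroxy-4-(2-methylbut-3-yn-2-yloxy)phenyl]ethan-1-one F1. Heating in N,N-diethylaniline at 200 °C should trigger an aromatic propargyl Claisen rearrangement to C3, a [1,5]-hydrogen shift to 3 and the oxa-6π closure. The fallback comes back to the route at 4.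

Step 4: tar formation during the hot sulfuration, slow hydrolysis of the hindered thioamide and sulfide-induced loss of the flanked methyl ether may occur. The fallback replaces the carbonyl transposition by an oxidative 1,2-aryl migration. It sets out from 6, which with PhI(OAc)2, HC(OMe)3 and H2SO4 (cat.) at 60 °C should form the enol ether and add the trivalent iodine reagent. The electron-rich aryl group then shifts, giving methyl 2-(5-methoxy-2,2-dimethylchroman-6-yl)acetate F2. Saponification (LiOH, THF/H2O, then HCl) comes back to the route at 8.

Step 6: acetylation of the chelated hydroxyl and acylal formation at the aldehyde may outrun acyl transfer from the mixed anhydride, and the arylacetic anhydride may self-condense. The fallback builds the lactone stepwise through an ester tether and sets out from 11 and 8. Aldehyde 11 is acetylated at its non-chelated hydroxyl only (Ac2O, 1 equiv, pyridine, 0 °C) to give 4-formyl-3-hydroxy-5-methoxyphenyl acetate F3. Steglich esterification with 8 (EDC, DMAP, CH2Cl2) gives 5-acetoxy-2-formyl-3-methoxyphenyl 2-(5-methoxy-2,2-dimethylchroman-6-yl)acetate F4. DBU then closes the ring by intramolecular Knoevenagel condensation. The fallback comes back to the route at 12, which is methanolysed as in step 6.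

Further compounds
F1 | step 1 | 1-[2-hydroxy-4-(2-methylbut-3-yn-2-yloxy)phenyl]ethan-1-one | CC(=O)c1ccc(OC(C)(C)C#C)cc1O
F2 | step 4 | methyl 2-(5-methoxy-2,2-dimethylchroman-6-yl)acetate | COC(=O)Cc1ccc2OC(C)(C)CCc2c1OC
F3 | step 6 | 4-formyl-3-hydroxy-5-methoxyphenyl acetate | CC(=O)Oc1cc(O)c(C=O)c(OC)c1
F4 | step 6 | 5-acetoxy-2-formyl-3-methoxyphenyl 2-(5-methoxy-2,2-dimethylchroman-6-yl)acetate | COc1c(CC(=O)Oc2cc(OC(C)=O)cc(OC)c2C=O)ccc2c1CCC(C)(C)O2
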